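In a closed, stirred vessel of constant volume, held at one temperature, substrate meets coupling partner and capture agent, and you follow how much ends up as product and how much as trapped intermediate.

| setting | spring | dawn | flask |
|---|---|---|---|
| substrate | 0.20 M | 0.45 M | 0.30 M |
| coupling partner | 0.33 M | 0.33 M | 0.330 M |
| capture agent | 0.015 M | 0.015 M | 0.0150 M |
| remark | run made earlier | run made earlier |  |
| time |  |  | 15 d |

- spring (time / d: product / %, trapped intermediate / %): 2.50: 20.0, 6.8; 5.00: 26.4, 7.4; 8.00: 28.7, 6.6; 10.0: 27.9, 7.3; 12.0: 28.2, 7.7; 15.0: 28.1, 6.6
- dawn (time / d: product / %, trapped intermediate / %): 1.04: 8.7, 3.0; 3.00: 23.0, 4.0; 5.00: 28.1, 3.3; 8.00: 29.7, 3.0; 12.0: 29.4, 3.0; 15.0: 29.5, 3.5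

(standard deviation of a reading: 0.3 percentage points)

- share of product in product plus trapped intermediate at 6.0 h
- share of product in product plus trapped intermediate at 50 h
- share of product in product plus trapped intermediate at 15 d
- which of product and trapped intermediate there is more of at 15 d



Suppose each capture agent holds one trapped intermediate, so that the capture agent is the limiting reagent of the trapping. Call the capture ceiling the starting c(capture agent) over the starting c(substrate), 5.00% for this flask: it is the most trapped intermediate you can expect, in percent of the substrate charged. The spring run has a ceiling of 7.50%, and its late readings run from 6.6% to 7.7%. The dawn run has 3.33%, and its late readings run from 3.0% to 3.5%.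

At 15.0 d product reads 28.1% in the spring run and 29.5% in the dawn run, so I take their mean, 28.8%, as my estimate for this flask at 15 d. That puts product ahead, with a share of 85.2% at 15 d. The ceiling gives no number for 6.0 h or 50 h.

The forecast, “It is therefore capped by the capture agent”, gave 30% at 6.0 h, 79% at 50 h and 85.7% at 15 d, with product ahead. The flask gives 14.6%, 78.5% and 85.1%, with product ahead.

    substrate → intermediate A (k = 0.393 h⁻¹)
    intermediate A ⇌ intermediate B (K = 0.597, k = 0.0186 h⁻¹)
    intermediate A → intermediate C (k = 0.0723 h⁻¹)
    intermediate C ⇌ product (K = 36.0, k = 0.0112 h⁻¹)
    intermediate C → decomposed reagent (k = 0.0239 h⁻¹)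
    capture agent + intermediate A → trapped intermediate (k = 1.19 L mol⁻¹ h⁻¹)

At 15 d this flask holds 4.95% of trapped intermediate under its ceiling of 5.00%. A neighbouring flask charged with 0.0060 M of capture agent has a ceiling of 2.00% and holds 1.98% at 15.0 d; the mean product reading and that ceiling give a share of 93.5%, and that neighbour shows 93.6%. In this flask at 0.0735 d, intermediate C has a half-life of 1.2 d by the step to decomposed reagent and 2.6 d by the forward step to product taken alone, so the step to decomposed reagent runs about twice as fast. At 15.0 d this flask holds 66.4% of decomposed reagent against 28.3% of product.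

All runs are simulated from invented constants.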